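**Retrosynthetic overview** (DHB 1 = the dihydrobenzofuran that carries the styryl arm; DHB 2 = the other one)
1. Target ⇐ global deprotection of 23; 23 ⇐ Friedel–Crafts union of cyclic acetal 22 (oxocarbenium at C2 of DHB 1) with C7–H of the DHB 2 fragment 14.
2. 14 ⇐ the same C2 arylation of cyclic acetal 12 with resorcinol (through its C4), then pivaloylation.
3. 12 and 22 ⇐ E-stilbenes 9 and 20 by an enantioselective oxidative 1,2-aryl shift (the 2,6-dioxygenated ring migrates and C3 is set); MOM loss then closes the furan ring onto the new acetal carbon.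
4. 20 ⇐ 9 (para C–H borylation, vinylation, Heck with 4-iodophenol); 9 ⇐ Negishi coupling of zincated resorcinol bis-MOM ether 2 with bromostyrene 6 (from resorcinol dipivalate and (E)-1,2-dibromoethene).
5. Ring order: furan ring of DHB 2 (step 5), its C2 aryl (step 7), furan ring of DHB 1 (step 10), DHB 1–DHB 2 bond (step 11).

Reagent and assumption: Lac*I(OAc)2 = dimethyl (2R,2'R)-2,2'-{[2-(diacetoxyiodo)-1,3-phenylene]bis(oxy)}dipropanoate, COC(=O)[C@@H](C)Oc1cccc(O[C@H](C)C(=O)OC)c1I(OC(C)=O)OC(C)=O; it is assumed to give the 3R series drawn, and if the first run on 9 shows the opposite sense its (S,S)-enantiomer is used in steps 5 and 10.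

**Step 1**
Reactants: 1 resorcinol
Product: 2 1,3-bis(methoxymethoxy)benzene
Conditions: NaH, MOMCl, DMF, 0 °C to rt
Reagents that add atoms: chloromethyl methyl ether, COCCl
Why: Williamson-type O-alkylation that installs the two MOM ethers needed as ortho-directing groups in step 4.

**Step 2**
Reactants: 1 resorcinol
Product: 3 1,3-phenylene bis(2,2-dimethylpropanoate)
Conditions: PivCl, Et3N, DMAP (cat.), CH2Cl2, 0 °C to rt
Reagents that add atoms: pivaloyl chloride, CC(C)(C)C(Cl)=O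
Why: Standard acylation; the pivalates keep these rings electron-poor in the later oxidation and Friedel–Crafts steps and survive the Pd, Ir, BF3 and acidic methanol conditions.

**Step 3**
Reactants: 3 1,3-phenylene bis(2,2-dimethylpropanoate); 4 (E)-1,2-dibromoethene (5 equiv)
Product: 6 5-[(E)-2-bromoethenyl]-1,3-phenylene bis(2,2-dimethylpropanoate), via arylboronate 5 (not isolated)
Conditions: [Ir(OMe)(cod)]2 (1.5 mol %), 4,4'-di-tert-butyl-2,2'-bipyridine, B2pin2 (0.6 equiv), THF, 80 °C; then 4, Pd(PPh3)4 (3 mol %), K3PO4, H2O, 45 °C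
Reagents that add atoms: none
Why: Sterically controlled iridium-catalysed C–H borylation goes to C5 (the only C–H with no ortho substituent), and the one-pot Suzuki–Miyaura coupling with excess E-dibromide stops after one C–Br bond with retention of alkene geometry.

**Step 4**
Reactants: 2 1,3-bis(methoxymethoxy)benzene; 6 5-[(E)-2-bromoethenyl]-1,3-phenylene bis(2,2-dimethylpropanoate)
Product: 9 5-{(E)-2-[2,6-bis(methoxymethoxy)phenyl]ethenyl}-1,3-phenylene bis(2,2-dimethylpropanoate), via aryllithium 7 (not isolated), via arylzinc chloride 8 (not isolated)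
Conditions: n-BuLi, THF, 0 °C; ZnCl2, 0 °C to rt; then 6, Pd2(dba)3 (2 mol %), SPhos, THF, 45 °C
Reagents that add atoms: none
Why: Directed ortho-metalation between the two MOM ethers, transmetalation to zinc (ester-tolerant) and Negishi coupling with the alkenyl bromide with retention of E geometry.

**Step 5**
Reactants: 9 5-{(E)-2-[2,6-bis(methoxymethoxy)phenyl]ethenyl}-1,3-phenylene bis(2,2-dimethylpropanoate)
Product: 11 5-[(2R,3R)-4-hydroxy-2-methoxy-2,3-dihydro-1-benzofuran-3-yl]-1,3-phenylene bis(2,2-dimethylpropanoate), via dimethyl acetal 10 (not isolated)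
Conditions: Lac*I(OAc)2 (1.2 equiv), TsOH (anhydrous), MeOH/CH2Cl2 1:4, −78 to −40 °C; Me2S; then HCl (1.25 M in MeOH), 0.02 M, 35 °C
Reagents that add atoms: methanol, CO
Why: Proposed new method: enantioselective oxidative 1,2-aryl shift of an E-stilbene with a lactate-derived chiral aryliodine diacetate, in which the trivalent iodine adds to one alkene face, MeOH opens the iodonium at the carbon next to the 2,6-dioxygenated ring, and that ring then migrates through a phenonium ion with inversion at the iodine-bearing carbon (kept from ionising by the electron-poor bis(pivaloyloxy)phenyl group), so the face choice fixes C3 as R, after which acid removes both MOM groups and closes the five-membered mixed acetal (C2 epimers both carried on); the closest known reactions are the racemic Koser-reagent rearrangement of stilbenes to diarylacetaldehyde acetals and chiral aryliodine 1,2-aryl migrations of 1,1-diarylalkenes and chalcones.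

**Step 6**
Reactants: 11 5-[(2R,3R)-4-hydroxy-2-methoxy-2,3-dihydro-1-benzofuran-3-yl]-1,3-phenylene bis(2,2-dimethylpropanoate)
Product: 12 5-[(2R,3R)-2-methoxy-4-{[tri(propan-2-yl)silyl]oxy}-2,3-dihydro-1-benzofuran-3-yl]-1,3-phenylene bis(2,2-dimethylpropanoate)
Conditions: TIPSCl, imidazole, DMF, rt
Reagents that add atoms: chlorotri(propan-2-yl)silane, CC(C)[Si](Cl)(C(C)C)C(C)C
Why: Basic silylation leaves the acetal untouched, and the bulky TIPS ether keeps this ring electron-rich while screening C5 for step 11.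

**Step 7**
Reactants: 12 5-[(2R,3R)-2-methoxy-4-{[tri(propan-2-yl)silyl]oxy}-2,3-dihydro-1-benzofuran-3-yl]-1,3-phenylene bis(2,2-dimethylpropanoate); 1 resorcinol (8 equiv)
Product: 14 4-[(2R,3R)-3-[3,5-bis(2,2-dimethylpropanoyloxy)phenyl]-4-{[tri(propan-2-yl)silyl]oxy}-2,3-dihydro-1-benzofuran-2-yl]-1,3-phenylene bis(2,2-dimethylpropanoate), via resorcinol adduct 13 (not isolated)
Conditions: BF3·OEt2, CH2Cl2/Et2O 4:1, −78 to −30 °C; aqueous wash; then PivCl, pyridine, DMAP, CH2Cl2, rt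
Reagents that add atoms: pivaloyl chloride, CC(C)(C)C(Cl)=O
Why: Lewis-acid ionisation of the cyclic acetal gives a 2-benzofuranylium (oxocarbenium) ion that resorcinol attacks through C4 (Friedel–Crafts C-arylation, as in aryl C-glycoside synthesis) on the face anti to the C3 aryl group, which sets C2 as R (2,3-trans), and pivaloylation then deactivates the new ring for step 11.

**Step 8**
Reactants: 9 5-{(E)-2-[2,6-bis(methoxymethoxy)phenyl]ethenyl}-1,3-phenylene bis(2,2-dimethylpropanoate); 15 bromoethene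
Product: 17 5-{(E)-2-[4-ethenyl-2,6-bis(methoxymethoxy)phenyl]ethenyl}-1,3-phenylene bis(2,2-dimethylpropanoate), via arylboronate 16 (not isolated)
Conditions: [Ir(OMe)(cod)]2 (2 mol %), 4,4'-di-tert-butyl-2,2'-bipyridine, B2pin2 (0.7 equiv), THF, 60 °C; then 15 (1 M in THF), Pd(dppf)Cl2 (3 mol %), K3PO4, H2O, 50 °C, sealed
Reagents that add atoms: none
Why: Iridium C–H borylation is confined to the only aromatic C–H without an ortho substituent (para to the alkene on the bis-MOM ring), and Suzuki–Miyaura coupling then installs the vinyl group.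

**Step 9**
Reactants: 18 4-iodophenol; 17 5-{(E)-2-[4-ethenyl-2,6-bis(methoxymethoxy)phenyl]ethenyl}-1,3-phenylene bis(2,2-dimethylpropanoate)
Product: 20 5-[(E)-2-{2,6-bis(methoxymethoxy)-4-[(E)-2-{4-[(2,2-dimethylpropanoyl)oxy]phenyl}ethenyl]phenyl}ethenyl]-1,3-phenylene bis(2,2-dimethylpropanoate), via aryl pivalate 19 (not isolated)
Conditions: PivCl, Et3N, DMF, 0 °C to rt; then 17, Pd(OAc)2 (3 mol %), P(o-tol)3, 90 °C
Reagents that add atoms: pivaloyl chloride, CC(C)(C)C(Cl)=O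
Why: In situ esterification protects the phenol, and the Mizoroki–Heck reaction arylates the terminal vinyl group at its β-carbon to give the E-stilbene while the internal diaryl alkene stays inert.

**Step 10**
Reactants: 20 5-[(E)-2-{2,6-bis(methoxymethoxy)-4-[(E)-2-{4-[(2,2-dimethylpropanoyl)oxy]phenyl}ethenyl]phenyl}ethenyl]-1,3-phenylene bis(2,2-dimethylpropanoate)
Product: 22 5-[(2R,3R)-4-hydroxy-2-methoxy-6-{(E)-2-[4-(2,2-dimethylpropanoyloxy)phenyl]ethenyl}-2,3-dihydro-1-benzofuran-3-yl]-1,3-phenylene bis(2,2-dimethylpropanoate), via dimethyl acetal 21 (not isolated)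
Conditions: Lac*I(OAc)2 (1.05 equiv), TsOH (anhydrous), MeOH/CH2Cl2 1:4, −78 °C; Me2S; then HCl (1.25 M in MeOH), 0.02 M, 35 °C
Reagents that add atoms: methanol, CO
Why: Proposed new method: the same enantioselective oxidative 1,2-aryl shift as in step 5, here also required to be chemoselective, which is expected because the alkene attached to the 2,6-bis(methoxymethoxy)aryl ring is far more electron-rich than the pivaloyloxystyryl alkene and so engages the trivalent iodine reagent first at −78 °C, the migrating ring again setting C3 as R before acid closes the furan ring; the closest known reaction is the racemic Koser-reagent stilbene rearrangement.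

**Step 11**
Reactants: 22 5-[(2R,3R)-4-hydroxy-2-methoxy-6-{(E)-2-[4-(2,2-dimethylpropanoyloxy)phenyl]ethenyl}-2,3-dihydro-1-benzofuran-3-yl]-1,3-phenylene bis(2,2-dimethylpropanoate); 14 (1.3 equiv)
Product: 23 TIPS-protected heptapivalate of the target (free OH only at C4 of DHB 1)
Conditions: BF3·OEt2 (2 equiv), 4 Å MS, CH2Cl2, −78 to −30 °C; Et3N quench
Reagents that add atoms: none
Why: The same oxocarbenium Friedel–Crafts arylation, in which the only activated C–H of 14 is C7 of its benzofuran ring (ortho to the ring oxygen, para to OTIPS, with C5 screened by the TIPS group and every other ring carrying pivalates), and attack anti to the C3 aryl group of the cation from 22 gives the 2,3-trans (2R,3R) ring of DHB 1.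

**Step 12**
Reactants: 23 TIPS-protected heptapivalate of the target
Product: 25 target CNP0217875.2 (all four ring stereocentres R), via heptapivalate 24 (not isolated)
Conditions: TBAF, THF, 0 °C; then NaOMe, MeOH, 0 °C to rt, argon, degassed; 1 M HCl to pH 5
Reagents that add atoms: none
Why: Fluoride desilylation followed by Zemplén-type methanolysis of the seven aryl pivalates, which touches neither the stereocentres nor the stilbene and avoids the acid that isomerises free-phenol dihydrobenzofurans of this type.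

**Compound list**
1 | resorcinol (benzene-1,3-diol) | Oc1cccc(O)c1 | starting material
2 | 1,3-bis(methoxymethoxy)benzene | COCOc1cccc(OCOC)c1 | intermediate
3 | 1,3-phenylene bis(2,2-dimethylpropanoate) | CC(C)(C)C(=O)Oc1cccc(OC(=O)C(C)(C)C)c1 | intermediate
4 | (E)-1,2-dibromoethene | Br/C=C/Br | starting material
5 | 5-(4,4,5,5-tetramethyl-1,3,2-dioxaborolan-2-yl)-1,3-phenylene bis(2,2-dimethylpropanoate) | CC(C)(C)C(=O)Oc1cc(B2OC(C)(C)C(C)(C)O2)cc(OC(=O)C(C)(C)C)c1 | intermediate (not isolated)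
6 | 5-[(E)-2-bromoethenyl]-1,3-phenylene bis(2,2-dimethylpropanoate) | CC(C)(C)C(=O)Oc1cc(/C=C/Br)cc(OC(=O)C(C)(C)C)c1 | intermediate
7 | [2,6-bis(methoxymethoxy)phenyl]lithium | [Li]c1c(OCOC)cccc1OCOC | intermediate (not isolated)
8 | [2,6-bis(methoxymethoxy)phenyl]zinc chloride | Cl[Zn]c1c(OCOC)cccc1OCOC | intermediate (not isolated)
9 | 5-{(E)-2-[2,6-bis(methoxymethoxy)phenyl]ethenyl}-1,3-phenylene bis(2,2-dimethylpropanoate) | COCOc1cccc(OCOC)c1/C=C/c1cc(OC(=O)C(C)(C)C)cc(OC(=O)C(C)(C)C)c1 | intermediate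
10 | 5-{(1R)-1-[2,6-bis(methoxymethoxy)phenyl]-2,2-dimethoxyethyl}-1,3-phenylene bis(2,2-dimethylpropanoate) | COC(OC)[C@@H](c1c(OCOC)cccc1OCOC)c1cc(OC(=O)C(C)(C)C)cc(OC(=O)C(C)(C)C)c1 | intermediate (not isolated)
11 | 5-[(2R,3R)-4-hydroxy-2-methoxy-2,3-dihydro-1-benzofuran-3-yl]-1,3-phenylene bis(2,2-dimethylpropanoate) (trans anomer drawn; the C2 epimer is carried along) | c1cc(O)c2c(c1)O[C@@H](OC)[C@@H]2c1cc(OC(=O)C(C)(C)C)cc(OC(=O)C(C)(C)C)c1 | intermediate
12 | 5-[(2R,3R)-2-methoxy-4-{[tri(propan-2-yl)silyl]oxy}-2,3-dihydro-1-benzofuran-3-yl]-1,3-phenylene bis(2,2-dimethylpropanoate) | c1cc(O[Si](C(C)C)(C(C)C)C(C)C)c2c(c1)O[C@@H](OC)[C@@H]2c1cc(OC(=O)C(C)(C)C)cc(OC(=O)C(C)(C)C)c1 | intermediate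
13 | 5-[(2R,3R)-2-(2,4-dihydroxyphenyl)-4-{[tri(propan-2-yl)silyl]oxy}-2,3-dihydro-1-benzofuran-3-yl]-1,3-phenylene bis(2,2-dimethylpropanoate) | c1ccc(O[Si](C(C)C)(C(C)C)C(C)C)c2c1O[C@@H](c1ccc(O)cc1O)[C@@H]2c1cc(OC(=O)C(C)(C)C)cc(OC(=O)C(C)(C)C)c1 | intermediate (not isolated)
14 | 4-[(2R,3R)-3-[3,5-bis(2,2-dimethylpropanoyloxy)phenyl]-4-{[tri(propan-2-yl)silyl]oxy}-2,3-dihydro-1-benzofuran-2-yl]-1,3-phenylene bis(2,2-dimethylpropanoate) | c1ccc(O[Si](C(C)C)(C(C)C)C(C)C)c2c1O[C@@H](c1ccc(OC(=O)C(C)(C)C)cc1OC(=O)C(C)(C)C)[C@@H]2c1cc(OC(=O)C(C)(C)C)cc(OC(=O)C(C)(C)C)c1 | intermediate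
15 | bromoethene (vinyl bromide) | C=CBr | starting material
16 | 5-{(E)-2-[2,6-bis(methoxymethoxy)-4-(4,4,5,5-tetramethyl-1,3,2-dioxaborolan-2-yl)phenyl]ethenyl}-1,3-phenylene bis(2,2-dimethylpropanoate) | COCOc1cc(B2OC(C)(C)C(C)(C)O2)cc(OCOC)c1/C=C/c1cc(OC(=O)C(C)(C)C)cc(OC(=O)C(C)(C)C)c1 | intermediate (not isolated)
17 | 5-{(E)-2-[4-ethenyl-2,6-bis(methoxymethoxy)phenyl]ethenyl}-1,3-phenylene bis(2,2-dimethylpropanoate) | COCOc1cc(C=C)cc(OCOC)c1/C=C/c1cc(OC(=O)C(C)(C)C)cc(OC(=O)C(C)(C)C)c1 | intermediate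
18 | 4-iodophenol | Oc1ccc(I)cc1 | starting material
19 | 4-iodophenyl 2,2-dimethylpropanoate | CC(C)(C)C(=O)Oc1ccc(I)cc1 | intermediate (not isolated)
20 | 5-[(E)-2-{2,6-bis(methoxymethoxy)-4-[(E)-2-{4-[(2,2-dimethylpropanoyl)oxy]phenyl}ethenyl]phenyl}ethenyl]-1,3-phenylene bis(2,2-dimethylpropanoate) | COCOc1cc(/C=C/c2ccc(OC(=O)C(C)(C)C)cc2)cc(OCOC)c1/C=C/c1cc(OC(=O)C(C)(C)C)cc(OC(=O)C(C)(C)C)c1 | intermediate
21 | 5-{(1R)-1-[2,6-bis(methoxymethoxy)-4-{(E)-2-[4-(2,2-dimethylpropanoyloxy)phenyl]ethenyl}phenyl]-2,2-dimethoxyethyl}-1,3-phenylene bis(2,2-dimethylpropanoate) | COC(OC)[C@@H](c1c(OCOC)cc(/C=C/c2ccc(OC(=O)C(C)(C)C)cc2)cc1OCOC)c1cc(OC(=O)C(C)(C)C)cc(OC(=O)C(C)(C)C)c1 | intermediate (not isolated)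
22 | 5-[(2R,3R)-4-hydroxy-2-methoxy-6-{(E)-2-[4-(2,2-dimethylpropanoyloxy)phenyl]ethenyl}-2,3-dihydro-1-benzofuran-3-yl]-1,3-phenylene bis(2,2-dimethylpropanoate) (trans anomer drawn; the C2 epimer is carried along) | CC(C)(C)C(=O)Oc1ccc(/C=C/c2cc(O)c3c(c2)O[C@@H](OC)[C@@H]3c2cc(OC(=O)C(C)(C)C)cc(OC(=O)C(C)(C)C)c2)cc1 | intermediate
23 | target skeleton, (2R,3R) in both dihydrobenzofurans, with pivalate esters on the styryl phenol, on both 3,5-dioxyphenyl rings and on the 2,4-dioxyphenyl ring, OTIPS at C4 of DHB 2 and free OH at C4 of DHB 1 | CC(C)(C)C(=O)Oc1ccc(/C=C/c2cc(O)c3c(c2)O[C@@H](c2ccc(O[Si](C(C)C)(C(C)C)C(C)C)c4c2O[C@@H](c2ccc(OC(=O)C(C)(C)C)cc2OC(=O)C(C)(C)C)[C@@H]4c2cc(OC(=O)C(C)(C)C)cc(OC(=O)C(C)(C)C)c2)[C@@H]3c2cc(OC(=O)C(C)(C)C)cc(OC(=O)C(C)(C)C)c2)cc1 | intermediate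
24 | as 23 but with free OH in place of OTIPS (heptapivalate) | CC(C)(C)C(=O)Oc1ccc(/C=C/c2cc(O)c3c(c2)O[C@@H](c2ccc(O)c4c2O[C@@H](c2ccc(OC(=O)C(C)(C)C)cc2OC(=O)C(C)(C)C)[C@@H]4c2cc(OC(=O)C(C)(C)C)cc(OC(=O)C(C)(C)C)c2)[C@@H]3c2cc(OC(=O)C(C)(C)C)cc(OC(=O)C(C)(C)C)c2)cc1 | intermediate (not isolated)
25 | 4-[(2R,3R)-3-(3,5-dihydroxyphenyl)-7-{(2R,3R)-3-(3,5-dihydroxyphenyl)-4-hydroxy-6-[(E)-2-(4-hydroxyphenyl)ethenyl]-2,3-dihydro-1-benzofuran-2-yl}-4-hydroxy-2,3-dihydro-1-benzofuran-2-yl]benzene-1,3-diol | Oc1ccc(/C=C/c2cc(O)c3c(c2)O[C@@H](c2ccc(O)c4c2O[C@@H](c2ccc(O)cc2O)[C@@H]4c2cc(O)cc(O)c2)[C@@H]3c2cc(O)cc(O)c2)cc1 | target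

**Totals**
Total step count: 12. Longest linear sequence: 8 steps (steps 2, 3, 4, 8, 9, 10, 11, 12 from resorcinol; the branch 2, 3, 4, 5, 6, 7, 11, 12 is equally long).

**Three steps most likely to fail**

Step 5 (new method). The facial selectivity of the chiral iodine reagent on an E-stilbene is untested, and participation of an ortho MOM oxygen could compete with the aryl shift. The fallback sets out from 9 and uses the known racemic rearrangement with achiral PhI(OH)OTs in MeOH, followed by the same acid stage. This gives 10 together with its mirror image, the (1S)-dimethyl acetal F1, and then 11 together with its mirror image, the (2S,3S)-cyclic acetal F2. Compound 11 is separated from F2 by preparative chiral SFC, so resolution replaces reagent control, and the route is rejoined at 11.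

Step 10 (new method on a substrate with two stilbene alkenes). If the oxidant does not discriminate between the two alkenes, the aryl shift is done before the second alkene exists. The fallback sets out from 10, isolated by stopping step 5 before the acid stage. Iridium-catalysed C–H borylation para on the bis-MOM ring gives the pinacol boronate F3. Suzuki–Miyaura coupling with 15 gives the vinyl arene F4. Heck reaction with 19 gives 21, and the route is rejoined at 21 (acid stage of step 10 to 22).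

Step 11 (fragment union). The oxocarbenium ion from 22 can lose H-3 to give an achiral 3-arylbenzofuran, or the arene may react too slowly or at the wrong site. The fallback replaces the cationic arylation by carbonyl addition and cyclodehydration and sets out from 14 and 22. Bromination of 14 with NBS in MeCN gives the 7-bromide F5, and Miyaura borylation (B2pin2, Pd(dppf)Cl2, KOAc) gives the 7-boronate F6. Hydrolysis of 22 (AcOH, THF/H2O) gives the lactol F7. Rhodium-catalysed 1,2-addition of F6 to the open aldehyde form of F7 ([Rh(OH)(cod)]2, dioxane/H2O, rt) gives the carbinol F8 as a mixture of carbinol epimers. PPTS in CH2Cl2 then ionises the electron-rich benzylic alcohol, and one of the two equivalent ortho phenols closes the thermodynamically preferred 2,3-trans ring, which rejoins the route at 23.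

**Further compounds**
F1 | step 5 | 5-{(1S)-1-[2,6-bis(methoxymethoxy)phenyl]-2,2-dimethoxyethyl}-1,3-phenylene bis(2,2-dimethylpropanoate) | COC(OC)[C@H](c1c(OCOC)cccc1OCOC)c1cc(OC(=O)C(C)(C)C)cc(OC(=O)C(C)(C)C)c1
F2 | step 5 | 5-[(2S,3S)-4-hydroxy-2-methoxy-2,3-dihydro-1-benzofuran-3-yl]-1,3-phenylene bis(2,2-dimethylpropanoate) | c1cc(O)c2c(c1)O[C@H](OC)[C@H]2c1cc(OC(=O)C(C)(C)C)cc(OC(=O)C(C)(C)C)c1
F3 | step 10 | 5-{(1R)-1-[2,6-bis(methoxymethoxy)-4-(4,4,5,5-tetramethyl-1,3,2-dioxaborolan-2-yl)phenyl]-2,2-dimethoxyethyl}-1,3-phenylene bis(2,2-dimethylpropanoate) | COC(OC)[C@@H](c1c(OCOC)cc(B2OC(C)(C)C(C)(C)O2)cc1OCOC)c1cc(OC(=O)C(C)(C)C)cc(OC(=O)C(C)(C)C)c1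
F4 | step 10 | 5-{(1R)-1-[4-ethenyl-2,6-bis(methoxymethoxy)phenyl]-2,2-dimethoxyethyl}-1,3-phenylene bis(2,2-dimethylpropanoate) | COC(OC)[C@@H](c1c(OCOC)cc(C=C)cc1OCOC)c1cc(OC(=O)C(C)(C)C)cc(OC(=O)C(C)(C)C)c1
F5 | step 11 | 4-[(2R,3R)-3-[3,5-bis(2,2-dimethylpropanoyloxy)phenyl]-7-bromo-4-{[tri(propan-2-yl)silyl]oxy}-2,3-dihydro-1-benzofuran-2-yl]-1,3-phenylene bis(2,2-dimethylpropanoate) | Brc1ccc(O[Si](C(C)C)(C(C)C)C(C)C)c2c1O[C@@H](c1ccc(OC(=O)C(C)(C)C)cc1OC(=O)C(C)(C)C)[C@@H]2c1cc(OC(=O)C(C)(C)C)cc(OC(=O)C(C)(C)C)c1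
F6 | step 11 | 4-[(2R,3R)-3-[3,5-bis(2,2-dimethylpropanoyloxy)phenyl]-7-(4,4,5,5-tetramethyl-1,3,2-dioxaborolan-2-yl)-4-{[tri(propan-2-yl)silyl]oxy}-2,3-dihydro-1-benzofuran-2-yl]-1,3-phenylene bis(2,2-dimethylpropanoate) | CC1(C)OB(OC1(C)C)c1ccc(O[Si](C(C)C)(C(C)C)C(C)C)c2c1O[C@@H](c1ccc(OC(=O)C(C)(C)C)cc1OC(=O)C(C)(C)C)[C@@H]2c1cc(OC(=O)C(C)(C)C)cc(OC(=O)C(C)(C)C)c1
F7 | step 11 | 5-[(2R,3R)-2,4-dihydroxy-6-{(E)-2-[4-(2,2-dimethylpropanoyloxy)phenyl]ethenyl}-2,3-dihydro-1-benzofuran-3-yl]-1,3-phenylene bis(2,2-dimethylpropanoate) (lactol, trans anomer drawn) | CC(C)(C)C(=O)Oc1ccc(/C=C/c2cc(O)c3c(c2)O[C@@H](O)[C@@H]3c2cc(OC(=O)C(C)(C)C)cc(OC(=O)C(C)(C)C)c2)cc1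
F8 | step 11 | carbinol from 1,2-addition of F6 to F7: (1R)-diarylmethine carrying the 2,6-dihydroxy-4-[(E)-4-(pivaloyloxy)styryl]phenyl and 3,5-bis(pivaloyloxy)phenyl groups, bonded to CH(OH) attached to C7 of the DHB 2 fragment (carbinol epimers) | CC(C)(C)C(=O)Oc1ccc(/C=C/c2cc(O)c(c(O)c2)[C@H](C(O)c2ccc(O[Si](C(C)C)(C(C)C)C(C)C)c3c2O[C@@H](c2ccc(OC(=O)C(C)(C)C)cc2OC(=O)C(C)(C)C)[C@@H]3c2cc(OC(=O)C(C)(C)C)cc(OC(=O)C(C)(C)C)c2)c2cc(OC(=O)C(C)(C)C)cc(OC(=O)C(C)(C)C)c2)cc1
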